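The γ-lactone (ring B) is cut at C7a–C1 and C1–O2, so the C1 carbonyl becomes carbon monoxide. The feature exploited is that C1 sits on C7a, ortho to C3a and its C3 carbinol; without C1, benzene ring A is a symmetric 3,5-dimethoxyphenyl group whose two ortho carbons (future C7a and C4) are equivalent. The C3 stereocentre can therefore be set on a symmetric aryl ketone and one ortho bromine added without isomers. A palladium-catalysed carbonylation then forms both bonds and closes ring B in one operation, leaving C3 untouched. Its precursor is the (S)-2-bromo-3,5-dimethoxyphenyl carbinol bearing a twelve-methylene chain that ends in a dioxolane-masked methyl ketone.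

Key step: step 7

Assumption: 1,11-dibromoundecane, tert-butyl acetoacetate and 3,5-dimethoxybenzoyl chloride are taken as catalogue chemicals; the side chain is 13-oxotetradecyl (twelve CH2 groups between C3 and the C13' carbonyl), and C3 is S in carbinol, lactone and target alike because O > aryl C > chain CH2 > H holds throughout.

Step 1
Reactants: 1 tert-butyl acetoacetate; 2 1,11-dibromoundecane
Product: 4 racemic tert-butyl 2-acetyl-13-bromotridecanoate, via sodium enolate 3 (not isolated)
Conditions: NaH (0.95 equiv), THF, 0 °C; then 2 (3 equiv), DMF co-solvent, 60 °C; excess 2 recovered by chromatography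
Reagents that add atoms: none
Why: Acetoacetic ester alkylation, in which the stabilised enolate C-alkylates one primary C–Br bond by SN2 while the threefold excess of the symmetric dibromide keeps reaction at the second terminus and double alkylation at C2 low; the C2 stereocentre is racemic and disappears in step 2.

Step 2
Reactants: 4 racemic tert-butyl 2-acetyl-13-bromotridecanoate
Product: 7 2-(12-bromododecyl)-2-methyl-1,3-dioxolane, via 2-acetyl-13-bromotridecanoic acid 5 (not isolated), via 14-bromotetradecan-2-one 6 (not isolated)
Conditions: TsOH·H2O (5 mol%), toluene, reflux until gas evolution stops; then HOCH2CH2OH (3 equiv), Dean–Stark, reflux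
Reagents that add atoms: ethylene glycol, OCCO
Why: Acid-catalysed loss of isobutene from the tert-butyl ester and thermal decarboxylation of the resulting β-keto acid give the methyl ketone, which is then converted to its dioxolane by acid-catalysed ketalisation with azeotropic removal of water, none of which touches a primary alkyl bromide.

Step 3
Reactants: 8 3,5-dimethoxybenzoyl chloride
Product: 9 N,3,5-trimethoxy-N-methylbenzamide
Conditions: MeNHOMe·HCl (1.1 equiv), K2CO3 (2.5 equiv), EtOAc/H2O, 0 °C → rt
Reagents that add atoms: N,O-dimethylhydroxylamine hydrochloride, CNOC.Cl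
Why: Schotten–Baumann acylation of the liberated hydroxylamine by the acid chloride is fast and should give the Weinreb amide, which permits clean mono-addition in step 4.

Step 4
Reactants: 7 2-(12-bromododecyl)-2-methyl-1,3-dioxolane; 9 N,3,5-trimethoxy-N-methylbenzamide
Product: 12 1-(3,5-dimethoxyphenyl)-13-(2-methyl-1,3-dioxolan-2-yl)tridecan-1-one, via [12-(2-methyl-1,3-dioxolan-2-yl)dodecyl]magnesium bromide 10 (not isolated), via magnesium-chelated tetrahedral adduct 11 (not isolated)
Conditions: 7, Mg turnings, I2 (cat.), THF, 45 °C; then 9 (1.2 equiv), THF, 0 °C → rt; sat. aq. NH4Cl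
Reagents that add atoms: none
Why: Grignard formation from a primary bromide tolerates the dioxolane, and the Weinreb ketone synthesis stops at the five-membered magnesium chelate until the buffered quench, so the aryl ketone should form without over-addition and with the ketal intact.

Step 5
Reactants: 12 1-(3,5-dimethoxyphenyl)-13-(2-methyl-1,3-dioxolan-2-yl)tridecan-1-one
Product: 13 (1S)-1-(3,5-dimethoxyphenyl)-13-(2-methyl-1,3-dioxolan-2-yl)tridecan-1-ol
Conditions: RuCl[(S,S)-TsDPEN](p-cymene) (1 mol%; TsDPEN = N-tosyl-1,2-diphenylethane-1,2-diamine), HCO2H (5 equiv), Et3N (6 equiv), CH2Cl2, 30 °C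
Reagents that add atoms: none
Why: Noyori asymmetric transfer hydrogenation, in which the Ru–H/N–H pair of the (S,S) catalyst transfers hydride and proton through a six-membered outer-sphere transition state that holds the aryl ring under the η6-arene by a CH/π contact, so hydride reaches the Re face of the aryl ketone and the S carbinol should result; the unhindered symmetric aryl ketone is the favourable case for this catalyst, loss of CO2 makes the reduction irreversible, and the amine-rich medium spares the dioxolane.

Step 6
Reactants: 13 (1S)-1-(3,5-dimethoxyphenyl)-13-(2-methyl-1,3-dioxolan-2-yl)tridecan-1-ol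
Product: 14 (1S)-1-(2-bromo-3,5-dimethoxyphenyl)-13-(2-methyl-1,3-dioxolan-2-yl)tridecan-1-ol
Conditions: NBS (1.0 equiv), MeCN/CH2Cl2, 0 °C, dark
Reagents that add atoms: N-bromosuccinimide, O=C1CCC(=O)N1Br
Why: Electrophilic aromatic bromination, where the equivalent C2 and C6 positions are each para to one methoxy group and ortho to the other while C4 is buried between two methoxy groups, so one equivalent of NBS should give the single 2-bromo isomer under neutral conditions that leave the carbinol, its configuration and the ketal alone.

Step 7
Reactants: 14 (1S)-1-(2-bromo-3,5-dimethoxyphenyl)-13-(2-methyl-1,3-dioxolan-2-yl)tridecan-1-ol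
Product: 15 (3S)-5,7-dimethoxy-3-[12-(2-methyl-1,3-dioxolan-2-yl)dodecyl]-2-benzofuran-1(3H)-one
Conditions: Pd(OAc)2 (5 mol%), 1,1'-bis(diphenylphosphino)ferrocene (dppf, 10 mol%), CO (1 atm), K2CO3 (2 equiv), DMF, 100 °C
Reagents that add atoms: carbon monoxide, [C-]#[O+]
Why: Zerovalent palladium, generated in the flask from Pd(OAc)2 and the diphosphine, inserts into the C7a–Br bond, CO then inserts into the aryl–palladium bond to give an aroyl complex of divalent palladium, and the C3 hydroxyl attacks the acyl carbon so that C7a–C1 and C1–O2 are formed and zerovalent palladium is released, carbonate taking up HBr. The closest known reaction type is the palladium-catalysed carbonylative lactonisation of 2-halobenzyl alcohols to phthalides, an intramolecular alkoxycarbonylation. Ring B closes in the 5-exo-trig mode, the oxygen adding to an acyl carbon whose C=O stays outside the new ring. No stereocentre is created, and because the C3–O and C3–H bonds are never broken the S configuration from step 5 should be carried through unchanged. The step needs chemoselectivity for CO insertion and acyl capture over β-hydride elimination from a palladium alkoxide, which would oxidise the carbinol and strip the bromine; the ortho relation of carbinol and aroylpalladium makes the five-membered capture fast, the CO atmosphere keeps the aryl–palladium intermediate short-lived and only a weak carbonate base is present, while chelating dppf at 100 °C is expected to cope with the electron-rich, doubly ortho-substituted C–Br bond.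

Step 8
Reactants: 15 (3S)-5,7-dimethoxy-3-[12-(2-methyl-1,3-dioxolan-2-yl)dodecyl]-2-benzofuran-1(3H)-one
Product: 16 CJ-13,108, (3S)-5,7-dimethoxy-3-(13-oxotetradecyl)-2-benzofuran-1(3H)-one
Conditions: 1 M aq. HCl, THF, rt
Reagents that add atoms: water, O
Why: Acid-catalysed acetal hydrolysis should free the C13' methyl ketone, while the lactone and the aryl methyl ethers are stable to dilute acid at room temperature and C3, whose cation would have both methoxy groups meta and an ortho acyl group, does not ionise, so the S centre is kept.

Compound list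
1 | tert-butyl acetoacetate (tert-butyl 3-oxobutanoate) | CC(=O)CC(=O)OC(C)(C)C | starting material
2 | 1,11-dibromoundecane | BrCCCCCCCCCCCBr | starting material
3 | sodium enolate of tert-butyl acetoacetate | [Na+].CC(=O)[CH-]C(=O)OC(C)(C)C | intermediate (not isolated)
4 | racemic tert-butyl 2-acetyl-13-bromotridecanoate | CC(=O)C(CCCCCCCCCCCBr)C(=O)OC(C)(C)C | intermediate
5 | racemic 2-acetyl-13-bromotridecanoic acid | CC(=O)C(CCCCCCCCCCCBr)C(=O)O | intermediate (not isolated)
6 | 14-bromotetradecan-2-one | CC(=O)CCCCCCCCCCCCBr | intermediate (not isolated)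
7 | 2-(12-bromododecyl)-2-methyl-1,3-dioxolane | CC1(CCCCCCCCCCCCBr)OCCO1 | intermediate
8 | 3,5-dimethoxybenzoyl chloride | COc1cc(cc(OC)c1)C(Cl)=O | starting material
9 | N,3,5-trimethoxy-N-methylbenzamide | COc1cc(cc(OC)c1)C(=O)N(C)OC | intermediate
10 | [12-(2-methyl-1,3-dioxolan-2-yl)dodecyl]magnesium bromide | CC1(CCCCCCCCCCCC[Mg]Br)OCCO1 | intermediate (not isolated)
11 | bromomagnesium 1-(3,5-dimethoxyphenyl)-1-[methoxy(methyl)amino]-13-(2-methyl-1,3-dioxolan-2-yl)tridecan-1-olate (racemic chelated tetrahedral adduct) | COc1cc(cc(OC)c1)C(O[Mg]Br)(N(C)OC)CCCCCCCCCCCCC2(C)OCCO2 | intermediate (not isolated)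
12 | 1-(3,5-dimethoxyphenyl)-13-(2-methyl-1,3-dioxolan-2-yl)tridecan-1-one | COc1cc(cc(OC)c1)C(=O)CCCCCCCCCCCCC2(C)OCCO2 | intermediate
13 | (1S)-1-(3,5-dimethoxyphenyl)-13-(2-methyl-1,3-dioxolan-2-yl)tridecan-1-ol | COc1cc(OC)cc(c1)[C@H](CCCCCCCCCCCCC2(C)OCCO2)O | intermediate
14 | (1S)-1-(2-bromo-3,5-dimethoxyphenyl)-13-(2-methyl-1,3-dioxolan-2-yl)tridecan-1-ol | COc1cc(OC)c(Br)c(c1)[C@H](CCCCCCCCCCCCC2(C)OCCO2)O | intermediate
15 | (3S)-5,7-dimethoxy-3-[12-(2-methyl-1,3-dioxolan-2-yl)dodecyl]-2-benzofuran-1(3H)-one | COc1cc(OC)c2c(c1)[C@H](CCCCCCCCCCCCC3(C)OCCO3)OC2=O | intermediate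
16 | CJ-13,108, (3S)-5,7-dimethoxy-3-(13-oxotetradecyl)-2-benzofuran-1(3H)-one | COc1cc(OC)c2c(c1)[C@H](CCCCCCCCCCCCC(C)=O)OC2=O | target

Total step count: 8. Longest linear sequence: 7 steps (1 → 4 → 7 → 12 → 13 → 14 → 15 → 16); step 3 is a one-step side branch.

Steps most likely to fail

Step 7. Oxidative addition into the hindered, electron-rich C–Br bond may be slow, and a palladium alkoxide may undergo β-hydride elimination, which oxidises the carbinol and removes the bromine. The fallback sets out from 14 and replaces catalysis by organolithium carboxylation. n-BuLi (2.2 equiv, THF, −78 °C) deprotonates the hydroxyl and exchanges bromine for lithium to give lithium (1S)-1-(2-lithio-3,5-dimethoxyphenyl)-13-(2-methyl-1,3-dioxolan-2-yl)tridecan-1-olate F1. Dry CO2 and then 1 M HCl to pH 3–4 at 0 °C give 2-[(1S)-1-hydroxy-13-(2-methyl-1,3-dioxolan-2-yl)tridecyl]-4,6-dimethoxybenzoic acid F2. This γ-hydroxy acid should lactonise spontaneously, returning to the route at 15. The C3–O bond is again untouched.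

Step 5. Facial discrimination between the aryl group and the long n-alkyl chain may be incomplete, or turnover may stall. The fallback sets out from 12 and changes the mode of asymmetric induction to a Corey–Bakshi–Shibata reduction. It uses (R)-Me-CBS oxazaborolidine [(3aR)-1-methyl-3,3-diphenyltetrahydro-1H,3H-pyrrolo[1,2-c][1,3,2]oxazaborole, 10 mol%] and BH3·SMe2 in THF at −20 °C. Selectivity then rests on the steric difference between aryl and CH2R in a Lewis-acid-bound ketone, not on a CH/π contact. The (R) catalyst should deliver the S carbinol, returning to the route at 13.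

Step 6. Regiocontrol may leak to C4, a second bromine may enter at C6, or NBS may oxidise the benzylic alcohol of an advanced chiral intermediate. The fallback sets out from 9 and moves the bromination to the start, where isomers can be removed by crystallisation. NBS in MeCN should give 2-bromo-N,3,5-trimethoxy-N-methylbenzamide F3. Addition of Grignard reagent 10 (THF, 0 °C → rt, aq. NH4Cl) gives 1-(2-bromo-3,5-dimethoxyphenyl)-13-(2-methyl-1,3-dioxolan-2-yl)tridecan-1-one F4. Reduction with the (R)-Me-CBS oxazaborolidine and BH3·SMe2, for which an ortho-bromoaryl ketone is a favourable substrate, returns to the route at 14 and bypasses steps 5 and 6.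

Further compounds
F1 | step 7 | lithium (1S)-1-(2-lithio-3,5-dimethoxyphenyl)-13-(2-methyl-1,3-dioxolan-2-yl)tridecan-1-olate | COc1cc(OC)c([Li])c(c1)[C@H](CCCCCCCCCCCCC2(C)OCCO2)O[Li]
F2 | step 7 | 2-[(1S)-1-hydroxy-13-(2-methyl-1,3-dioxolan-2-yl)tridecyl]-4,6-dimethoxybenzoic acid | COc1cc(OC)c(C(=O)O)c(c1)[C@H](CCCCCCCCCCCCC2(C)OCCO2)O
F0 | step 5 | none | none
F3 | step 6 | 2-bromo-N,3,5-trimethoxy-N-methylbenzamide | COc1cc(OC)c(Br)c(c1)C(=O)N(C)OC
F4 | step 6 | 1-(2-bromo-3,5-dimethoxyphenyl)-13-(2-methyl-1,3-dioxolan-2-yl)tridecan-1-one | COc1cc(OC)c(Br)c(c1)C(=O)CCCCCCCCCCCCC2(C)OCCO2
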